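**Remarks on the chemistry.** Atoms are numbered C1–C13 as in the ten-membered ring of the target (C1 and C3 ketones, C4–C5 epoxide, C7=C11 butenolide alkene, C13 acetoxymethyl). TBS = tert-butyldimethylsilyl, TES = triethylsilyl, PMB = 4-methoxybenzyl. Assumption: C3 is a disposable stereocentre (it ends as a ketone) and is set (S), so that its oxygen and the C6 oxygen lie on the same face of the C4=C5 alkene. The stereodescriptors of the key-step precursor and product were checked against the target: C4, C6, C8 and C10 have the target arrangement and C5 the opposite one, as one inversion requires. No structural correction was needed; the one design change is that C3 is carried as a PMB-protected carbinol instead of a ketone.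

## Structural features

The target is a ten-membered carbocycle (C1–C10). A butenolide is fused across C6–C7 (ring oxygen on C6, carbonyl C12, tetrasubstituted C7=C11 alkene with the C13 acetoxymethyl on C11), and a trans epoxide spans C4–C5, C4 also carrying a methyl group. C1 and C3 are ketones flanking the C2 methylene, C8 carries the (Z)-4-acetoxy-3-methylbut-2-enoate and C10 a methyl group; the configuration is 4S,5R,6R,8R,10R. C4, C5 and C6 are contiguous stereocentres, C8 is separated from C6 only by the sp2 carbon C7, and C10 stands alone next to the C1 carbonyl. The fragile points are: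
- the 1,3-diketone (acidic C2, transannular aldol or hemiketal formation);
- the epoxide, which is α to the C3 ketone and β to the acidic γ-hydrogen on C6 of the butenolide;
- the two allylic acetates and the Z side chain, which lactonises if its acetate is lost;
- the epimerisable C10.

The real difficulty is a medium ring with oxygen on seven of its ten carbons: closing it by bond formation costs entropy and transannular strain, and the sensitive groups leave little room for late corrections. The key step exploits that C1 and C7 are both at the carbonyl level (C7, the butenolide β-carbon, can come from a ketone) and are joined by the three-carbon bridge C8–C10 and the five-carbon bridge C2–C6. A C1=C7 double bond therefore turns the ring into a strain-free bicyclo[5.3.0]dec-1(7)-ene, on whose seven-membered ring the 4,5-oxygens are a cis diol, the precursor of the trans epoxide after one inversion.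

## Logic of the disconnections

**46 ⇒ 45 ⇒ 44.** No skeletal bond is cut; the C3 carbonyl is traced back to a carbinol and then to its PMB ether. This keeps the 1,3-dicarbonyl unit and its acidic C2 out of every earlier intermediate, so that base-mediated steps become possible. The forward steps must unmask and oxidise C3 without touching epoxide, lactone or esters.

**44 ⇒ 43 ⇒ 42 ⇒ 41.** The C5–O bond of the epoxide is cut, giving the cis 4,5-diol. A cis diol is what a cis ring alkene delivers, and one inversion at C5 turns it into the trans epoxide. The forward demand is sulfonylation of the secondary C5 hydroxyl only and ring closure by the C4 alkoxide faster than elimination towards C6.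

**41 ⇒ 39 + 9, then 39 ⇒ 38 ⇒ 37.** The acyl C–O bonds at C8 and C13 are cut. The side chain becomes a separate acid that already carries its acetate, and the ring compound is reduced to a diol. The forward demand is to distinguish a primary from a secondary hydroxyl and to keep the Z enoate intact.

**37 ⇒ 36 ⇒ 35 + 4, then 35 ⇒ 34.** The C7=C11 bond and the O6–C12 ester bond are cut. The butenolide with its C13 oxygen becomes an α-hydroxy ketone plus a phosphonate acid. The forward demand is an intramolecular olefination of a hindered ketone with a base too weak to enolise C6, C8 or C10.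

**34 ⇒ 32 (through 33).** C1 and C7 are reconnected by a double bond. The medium ring becomes a five/seven-fused bicycle on which all stereocentres can be set on a rigid frame. The forward step is a clean cleavage of a tetrasubstituted alkene. A 3-keto version of 32 would be a β,γ-unsaturated ketone and would give a 1,3,7-triketone whose C2 can attack C7 across the ring; the C3 ether removes both problems.

**32 ⇒ 31 ⇒ 30.** The C4–O and C5–O bonds are cut, leaving the C4=C5 ring alkene. The forward demand is dihydroxylation of the trisubstituted alkene only, on the face away from the C3 and C6 oxygens.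

**30 ⇒ 29.** The C4=C5 bond is cut (ring-closing metathesis). The seven-membered ring becomes two alkene arms held cis on a cyclopentene. The forward demand is closure onto a 1,1-disubstituted alkene flanked by an ether.

**29 ⇒ 28 ⇒ 27 ⇒ 24 + 25 (through 26).** The C6–C7 bond is cut and C6 is traced to a ketone. The C5–C6 arm becomes a commercial acrylamide and C6 is set by a catalyst. The forward demand is a halogen–metal exchange next to a silyl ether and discrimination of two alkenyl groups in the reduction.

**24 ⇒ 23 ⇒ 22 ⇒ 19 + 20 (through 21).** The C3–C4 bond is cut and C3 is traced to a ketone. The arm becomes an ester and an isopropenyl Grignard reagent, and C3 is again set by a catalyst. The forward demand is that the alkenyl bromide and the β,γ-alkene survive.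

**19 ⇒ 18 ⇒ 17 ⇒ 15.** The C8–H bond (ketone reduction) and the C7–Br bond are cut. The C8 oxygen comes from the enone carbonyl itself, not from an allylic oxidation, and reagent control gives the configuration trans to the C10 methyl.

**15 ⇒ 14 ⇒ 12 + 13, then 12 ⇒ 10 (through 11).** The C1–C2 bond (conjugate addition) and the C10–CH3 bond (conjugate addition anti to a silyloxy group) are cut. A ring-contracted monoterpene keto ester was weighed as the chiral source and set aside: its ester carbon would be C2 itself, so C3 would need a one-carbon homologation, and C8 would need an allylic oxidation of uncertain regiochemistry. In 12 the carbonyl is already C8 and C2–C3 arrive in one step.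

**4 ⇒ 3 ⇒ 2 ⇒ 1 and 9 ⇒ 8 ⇒ 5 (through 6 and 7).** The C11–C13 bond (hydroxymethylation of a phosphonoacetate) and the lactone C–O bond of a butenolide, whose ring fixes the Z geometry, are cut. Both fragments come from commercial materials in two or three steps.

## Other disconnections considered

**Alternative 1:** The cut is through C4–C5 and the epoxide C4–O bond at once. The seco compound is the sulfonium salt A1, with the sulfonium group on C4 next to the C3 ketone and the aldehyde C5 on a dihydrofuran. In the forward step Cs2CO3 makes the ylide, which adds to the aldehyde; the betaine closes to the epoxide with loss of the sulfide and gives the macrocycle A2.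
- In its favour: ring and trans epoxide appear in one step, the trans geometry following from reversible betaine formation, and the C8 and C13 esters are already in place.
- Against it here: keto-stabilised sulfonium ylides are reluctant epoxidising agents, the ylide carbon is fully substituted, and the ten-membered ring must close by C–C bond formation under dilution. C4 and C5 must both be set with only C6 as control, the aldehyde sits on an epimerisable C6, and the ylide can cyclopropanate the enoate or the vinylogous ester. The dihydrofuran must later be oxidised to the lactone beside an epoxide and allylic acetates.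
- Comparison: on structure Alternative 1 is the better plan for the epoxide (no diol and inversion) and the equal for carrying the esters. On mechanism the chosen plan is safer, since its ring arises by a cleavage of very high driving force that creates no stereocentre. On step economy Alternative 1 needs fewer steps after the key step but a longer build of A1, so the two should be about equal.

**Alternative 2:** The cut is through C6–C7 and O–C12. The seco compound A3 has a (Z)-β-iodo enoate at C7 and an epoxy aldehyde at C6. In the forward step CrCl2 with catalytic NiCl2 makes the alkenylchromium species, which adds to the aldehyde; the chromium alkoxide lactonises onto the cis ester and gives A4.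
- In its favour: this coupling is well precedented for medium rings and tolerates epoxide, ketone and silyl ethers. The butenolide forms in the same step, the alkene geometry is fixed by the iodide, and the trans epoxide can be set earlier by a reagent-controlled epoxidation.
- Against it here: the ten-membered ring closes by C–C bond formation (dilution, large excess of the divalent chromium salt, transannular strain). C6 is created in the ring closure under the control of the epoxide and the ring conformation only, the epoxy aldehyde is labile, and about six steps of oxidation and protecting-group exchange follow.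
- Comparison: on structure Alternative 2 is the better plan for the epoxide and the equal for the butenolide. On mechanism the chosen plan has the advantage that ring formation creates no stereocentre. On step economy Alternative 2 is the equal or slightly the better (two fragments, convergent), at the price of a less certain key step.

**Alternative 3:** The cut is through C3–C4, with the C4=C5 alkene coming from an alkyne. The seco compound is the ynal A5. In the forward step Ni(cod)2, an N-heterocyclic carbene and Et3SiH give an oxanickelacycle from the zerovalent nickel, the aldehyde and the alkyne; the silane cleaves it to the (E)-allylic silyl ether A6.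
- In its favour: the step is catalytic, and ring and alkene geometry arise together. The E alkene can be epoxidised directly to the trans epoxide, and C3 arrives protected.
- Against it here: the regiochemistry of alkyne insertion (ten-membered endocyclic against nine-membered exocyclic product) rests on the ligand. An E cyclodecene is strained, and the facial selectivity of the later epoxidation rests on the macrocycle conformation. Lactonisation, oxidation at C1 and C3 and protecting-group exchanges remain, and A5 with five stereocentres and a tetrasubstituted enoate is long to make.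
- Comparison: on structure Alternative 3 is the better plan for the origin of the trans epoxide and the equal for carrying C8 and C10. On mechanism the chosen cleavage has no regiochemical or conformational question. On step economy the two endgames are of similar length, so Alternative 3 is at best the equal.

Key step: step 21

## Route

**Step 1**
Reactants: 1 benzyl 2-(diethoxyphosphoryl)acetate
Product: 2 benzyl 2-(diethoxyphosphoryl)-3-hydroxypropanoate
Conditions: aq. CH2O (1.0 equiv), K2CO3 (cat.), THF, 0 °C
Reagents that add atoms: formaldehyde, C=O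
Why: Base-catalysed aldol-type hydroxymethylation of the doubly activated methylene; one equivalent of formaldehyde at 0 °C should stop at the mono-adduct because the second deprotonation needed for olefination is slower on the substituted phosphonate.

**Step 2**
Reactants: 2 benzyl 2-(diethoxyphosphoryl)-3-hydroxypropanoate
Product: 3 benzyl 3-[(tert-butyldimethylsilyl)oxy]-2-(diethoxyphosphoryl)propanoate
Conditions: TBSCl, imidazole, CH2Cl2, 0 °C → rt
Reagents that add atoms: tert-butyldimethylsilyl chloride, CC(C)(C)[Si](C)(C)Cl
Why: Imidazole-mediated silylation of a primary alcohol; the future C13 oxygen becomes an ether that survives the olefination base.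

**Step 3**
Reactants: 3 benzyl 3-[(tert-butyldimethylsilyl)oxy]-2-(diethoxyphosphoryl)propanoate
Product: 4 3-[(tert-butyldimethylsilyl)oxy]-2-(diethoxyphosphoryl)propanoic acid
Conditions: H2 (1 atm), Pd/C, EtOAc, rt
Reagents that add atoms: none
Why: Hydrogenolysis of the benzyl ester frees the acid without base, so the β-silyloxy phosphonate cannot eliminate; silyl ether and phosphonate are inert to H2.

**Step 4**
Reactants: 5 4-methylfuran-2(5H)-one
Product: 8 4-methoxybenzyl (Z)-4-acetoxy-3-methylbut-2-enoate, via potassium (Z)-4-hydroxy-3-methylbut-2-enoate 6 (not isolated), via 4-methoxybenzyl (Z)-4-hydroxy-3-methylbut-2-enoate 7 (not isolated)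
Conditions: KOH (1.0 equiv), MeOH/H2O, rt, evaporate; PMBCl, DMF, rt; then Ac2O, pyridine, DMAP (cat.), 0 °C
Reagents that add atoms: potassium hydroxide, [K+].[OH-]; 4-methoxybenzyl chloride, COc1ccc(CCl)cc1; acetic anhydride, CC(=O)OC(C)=O
Why: Saponification opens the butenolide and the ring fixes the Z geometry; O-alkylation of the carboxylate blocks relactonisation, and the primary alcohol is acetylated in the same flask (DMAP acyl transfer) before the hydroxy ester can cyclise.

**Step 5**
Reactants: 8 4-methoxybenzyl (Z)-4-acetoxy-3-methylbut-2-enoate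
Product: 9 (Z)-4-acetoxy-3-methylbut-2-enoic acid
Conditions: CF3CO2H, Et3SiH, CH2Cl2, 0 °C
Reagents that add atoms: none
Why: Acidolysis of the PMB ester (benzylic cation, reduced by the silane) leaves the acetate and the Z enoate untouched; no base is present that could open the acid to its lactone.

**Step 6**
Reactants: 10 (R)-4-[(tert-butyldimethylsilyl)oxy]cyclopent-2-en-1-one
Product: 12 (R)-4-methylcyclopent-2-en-1-one, via trans-3-methyl-4-silyloxycyclopentanone 11 (not isolated)
Conditions: MeMgBr, CuBr·SMe2 (10 mol %), THF, −78 °C, aq. NH4Cl; then DBU, CH2Cl2, 0 °C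
Reagents that add atoms: methylmagnesium bromide, C[Mg]Br
Why: Copper-catalysed conjugate addition anti to the silyloxy group sets C10, and E1cB loss of silanol from the β-silyloxy ketone moves the enone so that the new centre is γ; short exposure to DBU at 0 °C should limit migration of the alkene towards the methyl-bearing carbon.

**Step 7**
Reactants: 12 (R)-4-methylcyclopent-2-en-1-one; 13 tert-butyl[(1-methoxyethenyl)oxy]dimethylsilane
Product: 14 methyl 2-[(1S,5R)-5-methyl-3-[(tert-butyldimethylsilyl)oxy]cyclopent-2-en-1-yl]acetate
Conditions: MeCN, 50 °C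
Reagents that add atoms: none
Why: Mukaiyama–Michael addition with silyl transfer; the ketene acetal adds trans to the adjacent methyl group and leaves the regiodefined C8=C7 silyl enol ether that the next step needs.

**Step 8**
Reactants: 14 methyl 2-[(1S,5R)-5-methyl-3-[(tert-butyldimethylsilyl)oxy]cyclopent-2-en-1-yl]acetate
Product: 15 methyl 2-[(5R)-5-methyl-3-oxocyclopent-1-en-1-yl]acetate
Conditions: Pd(OAc)2 (10 mol %), O2 (1 atm), DMSO, 50 °C
Reagents that add atoms: none
Why: Saegusa–Ito dehydrogenation (palladium enolate at C7, β-hydride elimination from C1) restores the C1=C7 alkene, now carrying the C2–C3 arm; the neutral conditions do not touch the γ-stereocentre C10.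

**Step 9**
Reactants: 15 methyl 2-[(5R)-5-methyl-3-oxocyclopent-1-en-1-yl]acetate
Product: 17 methyl 2-[(5R)-2-bromo-5-methyl-3-oxocyclopent-1-en-1-yl]acetate, via dibromo ketone 16 (not isolated)
Conditions: Br2, CH2Cl2, −20 °C; then Et3N, 0 °C
Reagents that add atoms: bromine, BrBr
Why: Bromine addition to the enone alkene and E1cB dehydrobromination through the ketone enolate, the usual route to 2-bromo enones, put the halogen handle on C7.

**Step 10**
Reactants: 17 methyl 2-[(5R)-2-bromo-5-methyl-3-oxocyclopent-1-en-1-yl]acetate
Product: 18 methyl 2-[(3R,5R)-2-bromo-3-hydroxy-5-methylcyclopent-1-en-1-yl]acetate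
Conditions: (S)-2-methyl-CBS-oxazaborolidine (20 mol %), catecholborane, toluene, −78 °C; MeOH
Reagents that add atoms: none
Why: Corey–Bakshi–Shibata reduction; the bromoalkenyl side is the large group, so the (S)-catalyst should give the (R)-carbinol, C8 oxygen trans to the C10 methyl, under reagent control.

**Step 11**
Reactants: 18 methyl 2-[(3R,5R)-2-bromo-3-hydroxy-5-methylcyclopent-1-en-1-yl]acetate
Product: 19 methyl 2-[(3R,5R)-2-bromo-3-[(tert-butyldimethylsilyl)oxy]-5-methylcyclopent-1-en-1-yl]acetate
Conditions: TBSCl, imidazole, DMF, rt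
Reagents that add atoms: tert-butyldimethylsilyl chloride, CC(C)(C)[Si](C)(C)Cl
Why: Silylation of the allylic alcohol; protection also removes the chance of lactonisation onto the ester arm.

**Step 12**
Reactants: 19 methyl 2-[(3R,5R)-2-bromo-3-[(tert-butyldimethylsilyl)oxy]-5-methylcyclopent-1-en-1-yl]acetate; 20 isopropenylmagnesium bromide
Product: 22 1-[(3R,5R)-2-bromo-3-[(tert-butyldimethylsilyl)oxy]-5-methylcyclopent-1-en-1-yl]-3-methylbut-3-en-2-one, via Weinreb amide 21 (not isolated)
Conditions: MeNH(OMe)·HCl, i-PrMgCl, THF, −20 °C; then 20, −20 → 0 °C; aq. NH4Cl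
Reagents that add atoms: none
Why: One-flask Weinreb ketone synthesis: the magnesium amide converts the ester into the N-methoxy-N-methylamide, whose chelated adduct with the Grignard reagent collapses to the ketone only on work-up; the alkenyl bromide does not exchange with Grignard reagents at this temperature.

**Step 13**
Reactants: 22 1-[(3R,5R)-2-bromo-3-[(tert-butyldimethylsilyl)oxy]-5-methylcyclopent-1-en-1-yl]-3-methylbut-3-en-2-one
Product: 23 (2S)-1-[(3R,5R)-2-bromo-3-[(tert-butyldimethylsilyl)oxy]-5-methylcyclopent-1-en-1-yl]-3-methylbut-3-en-2-ol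
Conditions: (R)-2-methyl-CBS-oxazaborolidine (20 mol %), catecholborane, toluene, −78 °C; MeOH
Reagents that add atoms: none
Why: Corey–Bakshi–Shibata reduction with the isopropenyl group as the large substituent, so the (R)-catalyst should give the (S)-carbinol; catecholborane at −78 °C avoids hydroboration and migration of the β,γ-alkene.

**Step 14**
Reactants: 23 (2S)-1-[(3R,5R)-2-bromo-3-[(tert-butyldimethylsilyl)oxy]-5-methylcyclopent-1-en-1-yl]-3-methylbut-3-en-2-ol
Product: 24 4-methoxybenzyl ether of 23 at C3
Conditions: NaH, PMBCl, Bu4NI (cat.), DMF, 0 °C → rt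
Reagents that add atoms: 4-methoxybenzyl chloride, COc1ccc(CCl)cc1
Why: Williamson etherification; the PMB ether resists organolithium, fluoride, aqueous acetic acid and amide bases, cannot migrate to a neighbouring alkoxide, and is removed oxidatively at the end.

**Step 15**
Reactants: 24 4-methoxybenzyl ether of 23 at C3; 25 N-methoxy-N-methylprop-2-enamide
Product: 27 1-[(3R,5R)-5-[(tert-butyldimethylsilyl)oxy]-2-[(2S)-2-[(4-methoxybenzyl)oxy]-3-methylbut-3-en-1-yl]-3-methylcyclopent-1-en-1-yl]prop-2-en-1-one, via alkenyllithium 26 (not isolated)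
Conditions: t-BuLi (2.1 equiv), Et2O, −78 °C; then 25, −78 °C; AcOH quench
Reagents that add atoms: none
Why: Bromine–lithium exchange followed by acylation of the alkenyllithium with the Weinreb acrylamide (chelated adduct, no over-addition); the cold acidic quench keeps the liberated amine from adding to the vinyl ketone.

**Step 16**
Reactants: 27 1-[(3R,5R)-5-[(tert-butyldimethylsilyl)oxy]-2-[(2S)-2-[(4-methoxybenzyl)oxy]-3-methylbut-3-en-1-yl]-3-methylcyclopent-1-en-1-yl]prop-2-en-1-one
Product: 28 (1S)-allylic alcohol from 27 (C6 carbinol)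
Conditions: (R)-2-methyl-CBS-oxazaborolidine (20 mol %), catecholborane, toluene, −78 °C; MeOH
Reagents that add atoms: none
Why: Corey–Bakshi–Shibata reduction in which the tetrasubstituted cyclopentenyl group is the large and the vinyl group the small substituent; the (R)-catalyst should give the (S)-carbinol, C6 oxygen cis to the C8 oxygen, and 1,2-reduction is favoured at −78 °C.

**Step 17**
Reactants: 28 (1S)-allylic alcohol from 27 (C6 carbinol)
Product: 29 triethylsilyl ether of 28
Conditions: TESCl, imidazole, CH2Cl2, 0 °C
Reagents that add atoms: triethylsilyl chloride, CC[Si](Cl)(CC)CC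
Why: Silylation under mild basic conditions, which do not ionise the doubly allylic C6–O bond.

**Step 18**
Reactants: 29 triethylsilyl ether of 28
Product: 30 bicyclo[5.3.0]deca-1(7),4-diene (3S,6S,8R,10R; C3 OPMB; C6 OTES; C8 OTBS)
Conditions: second-generation Grubbs catalyst (H2IMes)(PCy3)Cl2Ru=CHPh (5 mol %), toluene, 80 °C
Reagents that add atoms: none
Why: Ring-closing metathesis; the ruthenium carbene forms at the vinyl group and closes onto the isopropenyl group, the two arms being held cis on the cyclopentene, to give the trisubstituted C4=C5 alkene; the tetrasubstituted C1=C7 alkene is inert.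

**Step 19**
Reactants: 30 bicyclo[5.3.0]deca-1(7),4-diene (3S,6S,8R,10R; C3 OPMB; C6 OTES; C8 OTBS)
Product: 31 cis-4,5-diol of 30 (3S,4S,5S,6R,8R,10R)
Conditions: OsO4 (5 mol %), N-methylmorpholine N-oxide, acetone/H2O, rt
Reagents that add atoms: osmium tetroxide, O=[Os](=O)(=O)=O; N-methylmorpholine N-oxide, C[N+]1([O-])CCOCC1
Why: Catalytic OsO4 dihydroxylation; the reagent should add to the more accessible trisubstituted alkene from the face anti to both allylic oxygens (C3 and C6), which sets C4 and C5 as the cis diol trans to the C6 oxygen; the hindered fusion alkene reacts far more slowly.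

**Step 20**
Reactants: 31 cis-4,5-diol of 30 (3S,4S,5S,6R,8R,10R)
Product: 32 4,5-acetonide of 31
Conditions: 2-methoxypropene, pyridinium p-toluenesulfonate (cat.), CH2Cl2, 0 °C
Reagents that add atoms: 2-methoxypropene, COC(C)=C
Why: Acid-catalysed ketalisation of the cis diol with the enol ether; afterwards only silyl ethers, an acetal and a benzylic ether face ozone.

**Step 21**
Reactants: 32 4,5-acetonide of 31
Product: 34 ten-membered 1,7-diketone (3S,4R,5S,6S,8R,10R; C3 OPMB; 4,5-acetonide; C6 OTES; C8 OTBS), via secondary ozonide 33 (not isolated)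
Conditions: O3/O2, CH2Cl2, NaHCO3, Sudan Red 7B (indicator), −78 °C; then Me2S, −78 °C → rt
Reagents that add atoms: ozone, [O-][O+]=O
Why: Ozone adds as a 1,3-dipole to C1=C7, the only alkene of 32 and a tetrasubstituted, electron-rich one; the primary ozonide cycloreverts to a carbonyl oxide and a ketone that stay tethered and recombine to the bridged 1,2,4-trioxolane 33, which Me2S reduces to the C1 and C7 ketones. The closest known reaction type is the ozonolysis of tetrasubstituted ring-fusion alkenes of fused bicycles to medium-ring diketones. The ten-membered ring is not closed by bond formation: it appears by scission of the bond shared by the five- and seven-membered rings, so there is no entropic penalty and no strained cyclisation transition state. No stereocentre is formed; C3, C4, C5, C6, C8 and C10 come unchanged from the rigid bicycle, and C6, C8 and C10 become α to ketones only under neutral, cold conditions. The step needs chemoselectivity for the alkene over the anisyl ring, which the large rate difference and indicator-controlled dosing of ozone should secure. It also needs a product that does not undergo transannular aldol or hemiketal formation: there is no free hydroxyl, the work-up is non-basic, and because C3 is an ether the product has no 1,3-dicarbonyl unit and no acidic C2.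

**Step 22**
Reactants: 34 ten-membered 1,7-diketone (C3 OPMB; 4,5-acetonide; C6 OTES; C8 OTBS)
Product: 35 6-hydroxy diketone
Conditions: HF·pyridine, pyridine, THF, 0 °C
Reagents that add atoms: none
Why: Fluoride-mediated desilylation; the TES ether is cleaved much faster than the hindered secondary TBS ether, and buffered HF does not enolise the ketones.

**Step 23**
Reactants: 35 6-hydroxy diketone; 4 3-[(tert-butyldimethylsilyl)oxy]-2-(diethoxyphosphoryl)propanoic acid
Product: 36 6-O-phosphonopropanoyl ester of 35
Conditions: DCC, DMAP (cat.), CH2Cl2, 0 °C → rt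
Reagents that add atoms: none
Why: Steglich esterification of the α-hydroxy ketone; the product is a mixture of epimers at the phosphonate carbon, a centre that disappears in the next step.

**Step 24**
Reactants: 36 6-O-phosphonopropanoyl ester of 35
Product: 37 butenolide (C13 OTBS; C8 OTBS; C3 OPMB; 4,5-acetonide; C1 ketone)
Conditions: LiCl, i-Pr2NEt, MeCN, 0 °C → rt
Reagents that add atoms: none
Why: Intramolecular Horner–Wadsworth–Emmons olefination: the lithium-chelated phosphonate anion adds to the adjacent C7 ketone (five-membered ring) and loses diethyl phosphate; the amine is too weak to enolise the ketones, and any loss of silanolate from the anion is reversible while olefination is not.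

**Step 25**
Reactants: 37 butenolide (C13 OTBS; C8 OTBS; C3 OPMB; 4,5-acetonide; C1 ketone)
Product: 38 8,13-diol
Conditions: HF·pyridine, THF, 0 °C → rt
Reagents that add atoms: none
Why: Desilylation of the primary and the secondary TBS ether; acetonide, PMB ether and butenolide are stable to HF·pyridine.

**Step 26**
Reactants: 38 8,13-diol
Product: 39 13-acetate with free C8 hydroxyl
Conditions: AcCl (1.1 equiv), 2,4,6-collidine, CH2Cl2, −78 °C
Reagents that add atoms: acetyl chloride, CC(=O)Cl
Why: Selective acylation of the primary allylic alcohol at low temperature with a hindered pyridine base; the secondary C8 hydroxyl reacts much more slowly.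

**Step 27**
Reactants: 39 13-acetate with free C8 hydroxyl; 9 (Z)-4-acetoxy-3-methylbut-2-enoic acid
Product: 41 C8 ester (13-acetate; 4,5-acetonide; C3 OPMB), via mixed anhydride 40 (not isolated)
Conditions: 9, 2,4,6-trichlorobenzoyl chloride, Et3N, toluene, rt; then 39, DMAP, toluene, rt
Reagents that add atoms: none
Why: Yamaguchi esterification through the mixed anhydride and DMAP; the acid already carries its acetate, so no free γ-hydroxy Z enoate, which would lactonise, is ever present.

**Step 28**
Reactants: 41 C8 ester (13-acetate; 4,5-acetonide; C3 OPMB)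
Product: 42 4,5-diol
Conditions: AcOH/H2O (4:1), 45 °C
Reagents that add atoms: none
Why: Acid-catalysed hydrolysis of the acetonide; esters, PMB ether and lactone tolerate aqueous acetic acid, and transannular hemiketals of the diol with the C1 ketone stay in equilibrium with the open form.

**Step 29**
Reactants: 42 4,5-diol
Product: 43 C5 methanesulfonate
Conditions: MsCl, Et3N, CH2Cl2, −40 °C
Reagents that add atoms: methanesulfonyl chloride, CS(=O)(=O)Cl
Why: Selective sulfonylation of the secondary C5 hydroxyl; the tertiary C4 hydroxyl does not react, and the low temperature keeps the amine from eliminating the sulfonate.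

**Step 30**
Reactants: 43 C5 methanesulfonate
Product: 44 trans-4,5-epoxide (C3 OPMB)
Conditions: KN(SiMe3)2 (1.05 equiv), THF, −78 → −30 °C
Reagents that add atoms: none
Why: Intramolecular Williamson reaction (3-exo-tet): kinetic deprotonation of the hydroxyl by one equivalent of base and backside attack of the C4 alkoxide on C5 with inversion give the trans epoxide; the ten-membered ring can reach the antiperiplanar O–C4–C5–O arrangement that the seven-membered ring could not.

**Step 31**
Reactants: 44 trans-4,5-epoxide (C3 OPMB)
Product: 45 3-hydroxy epoxide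
Conditions: DDQ, CH2Cl2/pH 7 phosphate buffer, 0 °C → rt
Reagents that add atoms: none
Why: Oxidative cleavage of the PMB ether (hydride abstraction, hydrolysis of the oxocarbenium ion) under buffered neutral conditions that spare epoxide, lactone and esters.

**Step 32**
Reactants: 45 3-hydroxy epoxide
Product: 46 CNP0274470.1
Conditions: Dess–Martin periodinane (1.1 equiv), NaHCO3, CH2Cl2, 0 °C
Reagents that add atoms: none
Why: Dess–Martin oxidation of the β-hydroxy ketone to the 1,3-diketone under buffered, non-basic conditions; a near-stoichiometric amount avoids over-oxidation at C2.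

## Compound list

1 | benzyl 2-(diethoxyphosphoryl)acetate | CCOP(=O)(OCC)CC(=O)OCc1ccccc1 | starting material
2 | benzyl 2-(diethoxyphosphoryl)-3-hydroxypropanoate (racemic) | CCOP(=O)(OCC)C(CO)C(=O)OCc1ccccc1 | intermediate
3 | benzyl 3-[(tert-butyldimethylsilyl)oxy]-2-(diethoxyphosphoryl)propanoate (racemic) | CCOP(=O)(OCC)C(CO[Si](C)(C)C(C)(C)C)C(=O)OCc1ccccc1 | intermediate
4 | 3-[(tert-butyldimethylsilyl)oxy]-2-(diethoxyphosphoryl)propanoic acid (racemic) | CCOP(=O)(OCC)C(CO[Si](C)(C)C(C)(C)C)C(=O)O | intermediate
5 | 4-methylfuran-2(5H)-one | CC1=CC(=O)OC1 | starting material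
6 | potassium (Z)-4-hydroxy-3-methylbut-2-enoate (not isolated) | [K+].[O-]C(=O)/C=C(/C)CO | intermediate
7 | 4-methoxybenzyl (Z)-4-hydroxy-3-methylbut-2-enoate (not isolated) | COc1ccc(COC(=O)/C=C(/C)CO)cc1 | intermediate
8 | 4-methoxybenzyl (Z)-4-acetoxy-3-methylbut-2-enoate | COc1ccc(COC(=O)/C=C(/C)COC(C)=O)cc1 | intermediate
9 | (Z)-4-acetoxy-3-methylbut-2-enoic acid | OC(=O)/C=C(/C)COC(C)=O | intermediate
10 | (R)-4-[(tert-butyldimethylsilyl)oxy]cyclopent-2-en-1-one | O=C1C=C[C@H](O[Si](C)(C)C(C)(C)C)C1 | starting material
11 | (3R,4R)-3-methyl-4-[(tert-butyldimethylsilyl)oxy]cyclopentan-1-one, trans (not isolated) | C[C@@H]1CC(=O)C[C@H]1O[Si](C)(C)C(C)(C)C | intermediate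
12 | (R)-4-methylcyclopent-2-en-1-one | C[C@@H]1CC(=O)C=C1 | intermediate
13 | tert-butyl[(1-methoxyethenyl)oxy]dimethylsilane | COC(=C)O[Si](C)(C)C(C)(C)C | starting material
14 | methyl 2-[(1S,5R)-5-methyl-3-[(tert-butyldimethylsilyl)oxy]cyclopent-2-en-1-yl]acetate (arm trans to methyl) | C[C@@H]1CC(O[Si](C)(C)C(C)(C)C)=C[C@H]1CC(=O)OC | intermediate
15 | methyl 2-[(5R)-5-methyl-3-oxocyclopent-1-en-1-yl]acetate | C[C@@H]1CC(=O)C=C1CC(=O)OC | intermediate
16 | methyl 2-[(2R)-1,5-dibromo-2-methyl-4-oxocyclopentyl]acetate, trans dibromide, both faces (not isolated) | C[C@@H]1CC(=O)C(Br)C1(Br)CC(=O)OC | intermediate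
17 | methyl 2-[(5R)-2-bromo-5-methyl-3-oxocyclopent-1-en-1-yl]acetate | C[C@@H]1CC(=O)C(Br)=C1CC(=O)OC | intermediate
18 | methyl 2-[(3R,5R)-2-bromo-3-hydroxy-5-methylcyclopent-1-en-1-yl]acetate | C[C@@H]1C[C@@H](O)C(Br)=C1CC(=O)OC | intermediate
19 | methyl 2-[(3R,5R)-2-bromo-3-[(tert-butyldimethylsilyl)oxy]-5-methylcyclopent-1-en-1-yl]acetate | C[C@@H]1C[C@@H](O[Si](C)(C)C(C)(C)C)C(Br)=C1CC(=O)OC | intermediate
20 | isopropenylmagnesium bromide | CC(=C)[Mg]Br | starting material
21 | 2-[(3R,5R)-2-bromo-3-[(tert-butyldimethylsilyl)oxy]-5-methylcyclopent-1-en-1-yl]-N-methoxy-N-methylacetamide (not isolated) | C[C@@H]1C[C@@H](O[Si](C)(C)C(C)(C)C)C(Br)=C1CC(=O)N(C)OC | intermediate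
22 | 1-[(3R,5R)-2-bromo-3-[(tert-butyldimethylsilyl)oxy]-5-methylcyclopent-1-en-1-yl]-3-methylbut-3-en-2-one | C[C@@H]1C[C@@H](O[Si](C)(C)C(C)(C)C)C(Br)=C1CC(=O)C(C)=C | intermediate
23 | (2S)-1-[(3R,5R)-2-bromo-3-[(tert-butyldimethylsilyl)oxy]-5-methylcyclopent-1-en-1-yl]-3-methylbut-3-en-2-ol | C[C@@H]1C[C@@H](O[Si](C)(C)C(C)(C)C)C(Br)=C1C[C@H](O)C(C)=C | intermediate
24 | 4-methoxybenzyl ether of 23 (C3 OPMB, C7 bromide, C8 OTBS) | C[C@@H]1C[C@@H](O[Si](C)(C)C(C)(C)C)C(Br)=C1C[C@H](OCc2ccc(OC)cc2)C(C)=C | intermediate
25 | N-methoxy-N-methylprop-2-enamide | C=CC(=O)N(C)OC | starting material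
26 | alkenyllithium from 24, lithium on C7 (not isolated) | C[C@@H]1C[C@@H](O[Si](C)(C)C(C)(C)C)C([Li])=C1C[C@H](OCc2ccc(OC)cc2)C(C)=C | intermediate
27 | 1-[(3R,5R)-5-[(tert-butyldimethylsilyl)oxy]-2-[(2S)-2-[(4-methoxybenzyl)oxy]-3-methylbut-3-en-1-yl]-3-methylcyclopent-1-en-1-yl]prop-2-en-1-one | C[C@@H]1C[C@@H](O[Si](C)(C)C(C)(C)C)C(C(=O)C=C)=C1C[C@H](OCc2ccc(OC)cc2)C(C)=C | intermediate
28 | (1S)-1-[(3R,5R)-5-[(tert-butyldimethylsilyl)oxy]-2-[(2S)-2-[(4-methoxybenzyl)oxy]-3-methylbut-3-en-1-yl]-3-methylcyclopent-1-en-1-yl]prop-2-en-1-ol | C[C@@H]1C[C@@H](O[Si](C)(C)C(C)(C)C)C([C@@H](O)C=C)=C1C[C@H](OCc2ccc(OC)cc2)C(C)=C | intermediate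
29 | triethylsilyl ether of 28 (C6 OTES) | C[C@@H]1C[C@@H](O[Si](C)(C)C(C)(C)C)C([C@@H](O[Si](CC)(CC)CC)C=C)=C1C[C@H](OCc2ccc(OC)cc2)C(C)=C | intermediate
30 | (3S,6S,8R,10R)-8-[(tert-butyldimethylsilyl)oxy]-3-[(4-methoxybenzyl)oxy]-4,10-dimethyl-6-[(triethylsilyl)oxy]bicyclo[5.3.0]deca-1(7),4-diene (target numbering) | C[C@@H]1C[C@@H](O[Si](C)(C)C(C)(C)C)C2=C1C[C@H](OCc3ccc(OC)cc3)C(C)=C[C@@H]2O[Si](CC)(CC)CC | intermediate
31 | (3S,4S,5S,6R,8R,10R)-4,5-diol of 30, cis diol trans to the C6 oxygen | C[C@@H]1C[C@@H](O[Si](C)(C)C(C)(C)C)C2=C1C[C@H](OCc3ccc(OC)cc3)[C@@](C)(O)[C@@H](O)[C@@H]2O[Si](CC)(CC)CC | intermediate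
32 | 4,5-acetonide of 31, bicyclo[5.3.0]dec-1(7)-ene with C3 OPMB, C6 OTES, C8 OTBS | C[C@@H]1C[C@@H](O[Si](C)(C)C(C)(C)C)C2=C1C[C@H](OCc4ccc(OC)cc4)[C@@]3(C)OC(C)(C)O[C@H]3[C@@H]2O[Si](CC)(CC)CC | intermediate
33 | secondary ozonide of 32, 1,2,4-trioxolane bridging C1 and C7, configuration at C1 and C7 not assigned (not isolated) | C[C@@H]1C[C@@H](O[Si](C)(C)C(C)(C)C)C2(OO3)[C@@H](O[Si](CC)(CC)CC)[C@@H]4OC(C)(C)O[C@]4(C)[C@@H](OCc5ccc(OC)cc5)CC13O2 | intermediate
34 | (3S,4R,5S,6S,8R,10R)-8-[(tert-butyldimethylsilyl)oxy]-4,5-(isopropylidenedioxy)-3-[(4-methoxybenzyl)oxy]-4,10-dimethyl-6-[(triethylsilyl)oxy]cyclodecane-1,7-dione (target numbering) | C[C@@H]1C[C@@H](O[Si](C)(C)C(C)(C)C)C(=O)[C@@H](O[Si](CC)(CC)CC)[C@@H]2OC(C)(C)O[C@]2(C)[C@@H](OCc3ccc(OC)cc3)CC1=O | intermediate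
35 | 6-hydroxy analogue of 34 | C[C@@H]1C[C@@H](O[Si](C)(C)C(C)(C)C)C(=O)[C@@H](O)[C@@H]2OC(C)(C)O[C@]2(C)[C@@H](OCc3ccc(OC)cc3)CC1=O | intermediate
36 | 6-O-[3-[(tert-butyldimethylsilyl)oxy]-2-(diethoxyphosphoryl)propanoyl] ester of 35, epimers at the phosphonate carbon | C[C@@H]1C[C@@H](O[Si](C)(C)C(C)(C)C)C(=O)[C@@H](OC(=O)C(CO[Si](C)(C)C(C)(C)C)P(=O)(OCC)OCC)[C@@H]2OC(C)(C)O[C@]2(C)[C@@H](OCc3ccc(OC)cc3)CC1=O | intermediate
37 | butenolide: 6,12-olide with C7=C11, C13 OTBS, C8 OTBS, C3 OPMB, 4,5-acetonide, C1 ketone | CC(C)(C)[Si](C)(C)OCC1=C2[C@@H](OC1=O)[C@@H]3OC(C)(C)O[C@]3(C)[C@@H](OCc4ccc(OC)cc4)CC(=O)[C@H](C)C[C@H]2O[Si](C)(C)C(C)(C)C | intermediate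
38 | 8,13-diol of 37 | OCC1=C2[C@@H](OC1=O)[C@@H]3OC(C)(C)O[C@]3(C)[C@@H](OCc4ccc(OC)cc4)CC(=O)[C@H](C)C[C@H]2O | intermediate
39 | 13-acetate of 38, C8 hydroxyl free | CC(=O)OCC1=C2[C@@H](OC1=O)[C@@H]3OC(C)(C)O[C@]3(C)[C@@H](OCc4ccc(OC)cc4)CC(=O)[C@H](C)C[C@H]2O | intermediate
40 | (Z)-4-acetoxy-3-methylbut-2-enoic 2,4,6-trichlorobenzoic anhydride (not isolated) | O=C(OC(=O)/C=C(/C)COC(C)=O)c1c(Cl)cc(Cl)cc1Cl | intermediate
41 | 8-O-[(Z)-4-acetoxy-3-methylbut-2-enoyl] 13-acetate with 4,5-acetonide and C3 OPMB | CC(=O)OCC1=C2[C@@H](OC1=O)[C@@H]3OC(C)(C)O[C@]3(C)[C@@H](OCc4ccc(OC)cc4)CC(=O)[C@H](C)C[C@H]2OC(=O)/C=C(/C)COC(C)=O | intermediate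
42 | 4,5-diol of 41 | CC(=O)OCC1=C2[C@@H](OC1=O)[C@H](O)[C@](C)(O)[C@@H](OCc3ccc(OC)cc3)CC(=O)[C@H](C)C[C@H]2OC(=O)/C=C(/C)COC(C)=O | intermediate
43 | 5-O-methanesulfonate of 42 | CC(=O)OCC1=C2[C@@H](OC1=O)[C@H](OS(C)(=O)=O)[C@](C)(O)[C@@H](OCc3ccc(OC)cc3)CC(=O)[C@H](C)C[C@H]2OC(=O)/C=C(/C)COC(C)=O | intermediate
44 | trans-4,5-epoxide with C3 OPMB | CC(=O)OCC1=C2[C@@H](OC1=O)[C@H]3O[C@]3(C)[C@@H](OCc4ccc(OC)cc4)CC(=O)[C@H](C)C[C@H]2OC(=O)/C=C(/C)COC(C)=O | intermediate
45 | 3-hydroxy trans-4,5-epoxide | CC(=O)OCC1=C2[C@@H](OC1=O)[C@H]3O[C@]3(C)[C@@H](O)CC(=O)[C@H](C)C[C@H]2OC(=O)/C=C(/C)COC(C)=O | intermediate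
46 | CNP0274470.1 (4S,5R,6R,8R,10R) | CC(=O)OCC1=C2[C@@H](OC1=O)[C@H]1O[C@]1(C)C(=O)CC(=O)[C@H](C)C[C@H]2OC(=O)/C=C(/C)COC(C)=O | target

## Step count and least certain steps

Total: 32 steps. Longest linear sequence: 27 steps (steps 6–32, from 10). Side branches: steps 1–3 (acid 4) and steps 4–5 (acid 9).

**Step 21 (key step).** Ozone may attack the anisyl ring if the end point is overshot. The tethered carbonyl oxide and ketone of a tetrasubstituted alkene may also recombine slowly, so that peroxidic oligomers form, or the alkene may be partly epoxidised. Fallback, a stepwise glycol cleavage that leaves the disconnection unchanged: from 32, stoichiometric OsO4 in pyridine should add to the only remaining alkene and give the cis-1,7-diol F1. Pb(OAc)4 in benzene/pyridine at 0 °C then cleaves the ditertiary cis glycol to 34, where the route is rejoined. The PMB ether is inert to both reagents.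

**Step 30 (epoxide closure).** The base may remove the acidic γ-hydrogen on C6 of the butenolide, so that the sulfonate is lost across C5–C6 (E1cB) instead of being displaced, or the alkoxide may attack an acetate. Fallback: from diol 42, Mitsunobu-type cyclodehydration (PPh3, diisopropyl azodicarboxylate, toluene, rt → 60 °C). The oxyphosphonium group forms on the secondary C5 hydroxyl and is displaced by the tertiary C4 oxygen with inversion under neutral conditions. This leads directly to 44 and makes no new compound (F0).

**Step 16 (reduction at C6).** The catalyst may discriminate poorly between two alkenyl substituents, or may be mismatched with the neighbouring C8 centre, so that facial selectivity is low. Fallback, substrate control on the bicycle: from 27, ring-closing metathesis (second-generation Hoveyda–Grubbs catalyst, toluene, 80 °C) should give the bicyclic cross-conjugated dienone F2. Luche reduction (NaBH4, CeCl3, MeOH, −78 °C) should deliver hydride anti to the C8 silyloxy group and give the bicyclic C6 alcohol F3, and TESCl/imidazole brings it back to 30.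

**Step 27 (esterification at C8).** The Z enoate may isomerise by reversible conjugate addition of DMAP, the acetoxy oxygen may attack the activated carboxyl, or the hindered C8 hydroxyl may be acylated slowly. Fallback, with the side-chain oxygen carried as a silyl ether: 5 is opened with KOH and silylated (TBSCl, imidazole; K2CO3, aqueous MeOH work-up) to (Z)-4-[(tert-butyldimethylsilyl)oxy]-3-methylbut-2-enoic acid F4. Yamaguchi coupling of F4 with 39 gives the silyloxy ester F5, HF·pyridine gives the hydroxy ester F6, and immediate acetylation (Ac2O, pyridine, 0 °C) gives 41.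

## Further compounds

F1 | step 21 | cis-1,7-diol of 32 (face of addition not assigned) | C[C@@H]1C[C@@H](O[Si](C)(C)C(C)(C)C)C2(O)C1(O)C[C@H](OCc4ccc(OC)cc4)[C@@]3(C)OC(C)(C)O[C@H]3[C@@H]2O[Si](CC)(CC)CC
F0 | step 30 | none | none
F2 | step 16 | bicyclo[5.3.0]deca-1(7),4-dien-6-one with C3 OPMB and C8 OTBS | C[C@@H]1C[C@@H](O[Si](C)(C)C(C)(C)C)C2=C1C[C@H](OCc3ccc(OC)cc3)C(C)=CC2=O
F3 | step 16 | bicyclic C6 alcohol (30 without its triethylsilyl group) | C[C@@H]1C[C@@H](O[Si](C)(C)C(C)(C)C)C2=C1C[C@H](OCc3ccc(OC)cc3)C(C)=C[C@@H]2O
F4 | step 27 | (Z)-4-[(tert-butyldimethylsilyl)oxy]-3-methylbut-2-enoic acid | OC(=O)/C=C(/C)CO[Si](C)(C)C(C)(C)C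
F5 | step 27 | 8-O-[(Z)-4-[(tert-butyldimethylsilyl)oxy]-3-methylbut-2-enoyl] analogue of 41 | CC(=O)OCC1=C2[C@@H](OC1=O)[C@@H]3OC(C)(C)O[C@]3(C)[C@@H](OCc4ccc(OC)cc4)CC(=O)[C@H](C)C[C@H]2OC(=O)/C=C(/C)CO[Si](C)(C)C(C)(C)C
F6 | step 27 | 8-O-[(Z)-4-hydroxy-3-methylbut-2-enoyl] analogue of 41 | CC(=O)OCC1=C2[C@@H](OC1=O)[C@@H]3OC(C)(C)O[C@]3(C)[C@@H](OCc4ccc(OC)cc4)CC(=O)[C@H](C)C[C@H]2OC(=O)/C=C(/C)CO
A1 | alternative 1 | seco sulfonium triflate with C4 tetrahydrothiophenium, C5 aldehyde, C1 methyl enol ether and dihydrofuran | O=C[C@@H]1OCC(COC(C)=O)=C1[C@H](OC(=O)/C=C(/C)COC(C)=O)C[C@@H](C)/C(OC)=C\C(=O)C(C)[S+]2CCCC2.[O-]S(=O)(=O)C(F)(F)F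
A2 | alternative 1 | trans-epoxy macrocycle with C1 methyl enol ether and dihydrofuran | CC(=O)OCC1=C2[C@@H](OC1)[C@H]1O[C@]1(C)C(=O)/C=C(OC)\[C@H](C)C[C@H]2OC(=O)/C=C(/C)COC(C)=O
A3 | alternative 2 | seco (Z)-β-iodo enoate with C6 epoxy aldehyde, C3 and C13 TBS ethers and C8 PMB ether | O=C[C@H]1O[C@]1(C)[C@@H](O[Si](C)(C)C(C)(C)C)CC(=O)[C@H](C)C[C@@H](OCc2ccc(OC)cc2)/C(I)=C(\CO[Si](C)(C)C(C)(C)C)C(=O)OC
A4 | alternative 2 | bicyclic butenolide with C3 and C13 TBS ethers and C8 PMB ether | CC(C)(C)[Si](C)(C)OCC1=C2[C@@H](OC1=O)[C@H]1O[C@]1(C)[C@@H](O[Si](C)(C)C(C)(C)C)CC(=O)[C@H](C)C[C@H]2OCc1ccc(OC)cc1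
A5 | alternative 3 | seco ynal with C3 aldehyde and C4≡C5 alkyne | O=CC[C@H](O[Si](C)(C)C(C)(C)C)[C@H](C)C[C@@H](OCc1ccc(OC)cc1)/C(=C(\CO[Si](C)(C)C(C)(C)C)C(=O)OC)[C@@H](O[Si](CC)(CC)CC)C#CC
A6 | alternative 3 | ten-membered (E)-allylic triethylsilyl ether | CC[Si](CC)(CC)O[C@@H]1C[C@H](O[Si](C)(C)C(C)(C)C)[C@H](C)C[C@@H](OCc2ccc(OC)cc2)/C(=C(\CO[Si](C)(C)C(C)(C)C)C(=O)OC)[C@@H](O[Si](CC)(CC)CC)/C=C1\C
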